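**Strategy.** Everything rests on closing the cyclohexane of the 3-oxo half (C5a, C6, C7, C8, C9, C9a; 1-benzoxepine locants) last, through its C5a–C6 bond. The precursor 19 already holds the complete left bicycle; its right half is an open chain with two (S)-epoxides and a (Z)-allylsilane. One silyl triflate operation lets the inner epoxide oxygen open the outer epoxide (oxepane) and the allylsilane open the resulting epoxonium at its tertiary carbon (cyclohexane). The step exploits the anti arrangement of O1–C9a and C5a–C6 across the ring fusion, the quaternary methyl-bearing C5a, and the one-carbon branch on C7, which emerges as a methylidene for later hydration and acetylation.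

Key step: step 12

Remark: both halves are named as decahydro-1-benzoxepines (O1, C2, C3, C4, C5, C5a, C6, C7, C8, C9, C9a); C6 carries the two-carbon linker and C7 the tertiary acetate.
Assumption: (3R,6E)-nerolidol is not taken as purchasable and is made in steps 1–3; the L-fructose-derived enantiomer of the Shi ketone is taken as a purchasable catalyst.

**Route**

Step 1
Reactants: 1 (2E,6E)-farnesol
Product: 2 (2R,3R)-2,3-epoxyfarnesol
Conditions: t-BuOOH, Ti(OiPr)4 (cat.), D-(−)-diethyl tartrate, 4 Å molecular sieves, CH2Cl2, −20 °C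
Reagents that add atoms: tert-butyl hydroperoxide CC(C)(C)OO
Why: Sharpless asymmetric epoxidation, in which the titanium tartrate complex binds the allylic hydroxyl and delivers oxygen only to the 2,3-alkene, D-(−)-tartrate giving the (2R,3R) epoxide whose C3 becomes the C7 carbinol centre of the left half.

Step 2
Reactants: 2 (2R,3R)-2,3-epoxyfarnesol
Product: 3 (2S,3R)-2-(iodomethyl)-3-methyl-3-[(3E)-4,8-dimethylnona-3,7-dien-1-yl]oxirane
Conditions: I2, PPh3, imidazole, THF, 0 °C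
Reagents that add atoms: iodine II
Why: Appel-type iodination of the primary alcohol under buffered conditions leaves the epoxide and both trisubstituted alkenes untouched and creates no stereocentre.

Step 3
Reactants: 3 (2S,3R)-2-(iodomethyl)-3-methyl-3-[(3E)-4,8-dimethylnona-3,7-dien-1-yl]oxirane
Product: 4 (3R,6E)-nerolidol
Conditions: Zn dust, EtOH, reflux
Reagents that add atoms: none
Why: Zinc inserts into the C–I bond and the organozinc eliminates the β-oxygen (reductive epoxide opening), transposing the functionality to the tertiary allylic alcohol with the C3 configuration untouched.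

Step 4
Reactants: 4 (3R,6E)-nerolidol
Product: 5 (3R,6E)-nerolidyl acetate
Conditions: Ac2O, DMAP, Et3N, CH2Cl2, rt
Reagents that add atoms: acetic anhydride CC(=O)OC(C)=O
Why: DMAP-catalysed acetylation installs the left-half tertiary acetate while the carbinol is still unhindered and removes a hydroxyl that would otherwise open the 6,7-epoxide made in the next step.

Step 5
Reactants: 5 (3R,6E)-nerolidyl acetate
Product: 6 (3R)-5-[(2S,3S)-3-{2-[(2S)-3,3-dimethyloxiran-2-yl]ethyl}-3-methyloxiran-2-yl]-3-methylpent-1-en-3-yl acetate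
Conditions: L-fructose-derived Shi ketone (0.6 equiv), Oxone, K2CO3, Bu4NHSO4, borate buffer pH 10.5, MeCN–dimethoxymethane–H2O, 0 °C
Reagents that add atoms: Oxone (potassium peroxymonosulfate) [K+].[O-]S(=O)(=O)OO
Why: Shi epoxidation, in which the chiral dioxirane epoxidises the two electron-rich trisubstituted alkenes through a spiro transition state and ignores the monosubstituted vinyl group, this enantiomer of the ketone giving the (S,S) and (S) epoxides that later fix C9a, C5a and C3 of the left half.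

Step 6
Reactants: 6 (3R)-5-[(2S,3S)-3-{2-[(2S)-3,3-dimethyloxiran-2-yl]ethyl}-3-methyloxiran-2-yl]-3-methylpent-1-en-3-yl acetate; 7 allyltrimethylsilane
Product: 8 (2E,4R)-6-[(2S,3S)-3-{2-[(2S)-3,3-dimethyloxiran-2-yl]ethyl}-3-methyloxiran-2-yl]-4-methyl-1-(trimethylsilyl)hex-2-en-4-yl acetate
Conditions: 7 (5 equiv), second-generation Hoveyda–Grubbs catalyst (5 mol%), CH2Cl2, 40 °C
Reagents that add atoms: none
Why: Olefin cross-metathesis between the hindered vinyl group, which cannot homodimerise, and an excess of the unhindered allylsilane should give the E-allylsilane with release of ethene, epoxides and ester being inert to the ruthenium carbene.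

Step 7
Reactants: 8 (2E,4R)-6-[(2S,3S)-3-{2-[(2S)-3,3-dimethyloxiran-2-yl]ethyl}-3-methyloxiran-2-yl]-4-methyl-1-(trimethylsilyl)hex-2-en-4-yl acetate
Product: 10 (3S,5aS,6S,7R,9aS)-6-ethenyl-2,2,5a,7-tetramethyl-3-(triethylsilyloxy)decahydro-1-benzoxepin-7-yl acetate, via left epoxonium triflate 9 (not isolated)
Conditions: Et3SiOTf (1.2 equiv), 2,6-di-tert-butyl-4-methylpyridine, CH2Cl2, −78 °C; aq. NaHCO3
Reagents that add atoms: triethylsilyl trifluoromethanesulfonate CC[Si](CC)(CC)OS(=O)(=O)C(F)(F)F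
Why: Silyl-triflate-triggered tandem oxa-/carbacyclisation of a 1,5-diepoxide, in which the silylated terminal epoxide is opened at its tertiary carbon by the inner epoxide oxygen (oxepane, C3 kept as S) and the epoxonium is opened with inversion at its tertiary carbon by the γ-carbon of the allylsilane in a 6-exo chair that keeps the C7 methyl and the new vinyl group equatorial, which sets C5a (S) and C6 (S) and keeps C9a (S).

Step 8
Reactants: 11 geranyl bromide; 12 propargyl bromide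
Product: 14 (5E)-6,10-dimethylundeca-5,9-dien-1-yne, via 1,3-dilithiopropyne 13 (not isolated)
Conditions: 12, n-BuLi (2 equiv), TMEDA, Et2O, −78 °C; then 11, −78 °C → rt; H2O
Reagents that add atoms: none
Why: The propargylic carbanion of 1,3-dilithiopropyne displaces the primary allylic bromide by SN2 and the remaining acetylide is protonated on work-up, giving the terminal enyne without touching the E-alkene.

Step 9
Reactants: 14 (5E)-6,10-dimethylundeca-5,9-dien-1-yne
Product: 16 trimethyl[(2Z,5E)-2-(iodomethylidene)-6,10-dimethylundeca-5,9-dien-1-yl]silane, via alkenylcopper 15 (not isolated)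
Conditions: Me3SiCH2MgCl, CuBr·SMe2, Et2O–Me2S, −40 → 0 °C; then I2 (1.0 equiv), THF, −40 °C
Reagents that add atoms: (trimethylsilyl)methylmagnesium chloride C[Si](C)(C)C[Mg]Cl; iodine II
Why: Syn carbocupration of the terminal alkyne (Normant type) puts the silylmethyl group on the internal carbon and copper on the terminal one, and iodinolysis with retention gives the Z-iodoalkene, the geometry that later places the linker equatorial.

Step 10
Reactants: 16 trimethyl[(2Z,5E)-2-(iodomethylidene)-6,10-dimethylundeca-5,9-dien-1-yl]silane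
Product: 17 trimethyl[(2Z)-2-(iodomethylidene)-4-[(2S,3S)-3-{2-[(2S)-3,3-dimethyloxiran-2-yl]ethyl}-3-methyloxiran-2-yl]butyl]silane
Conditions: L-fructose-derived Shi ketone (0.6 equiv), Oxone, K2CO3, Bu4NHSO4, borate buffer pH 10.5, MeCN–dimethoxymethane–H2O, 0 °C
Reagents that add atoms: Oxone (potassium peroxymonosulfate) [K+].[O-]S(=O)(=O)OO
Why: Shi epoxidation should again select the two trialkyl-substituted alkenes, the iodine-bearing alkene being deactivated and shielded, and this enantiomer of the ketone gives the (S,S) and (S) epoxides.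

Step 11
Reactants: 10 (3S,5aS,6S,7R,9aS)-6-ethenyl-2,2,5a,7-tetramethyl-3-(triethylsilyloxy)decahydro-1-benzoxepin-7-yl acetate; 17 trimethyl[(2Z)-2-(iodomethylidene)-4-[(2S,3S)-3-{2-[(2S)-3,3-dimethyloxiran-2-yl]ethyl}-3-methyloxiran-2-yl]butyl]silane
Product: 19 (3S,5aS,6S,7R,9aS)-6-[(3Z)-6-[(2S,3S)-3-{2-[(2S)-3,3-dimethyloxiran-2-yl]ethyl}-3-methyloxiran-2-yl]-4-[(trimethylsilyl)methyl]hex-3-en-1-yl]-2,2,5a,7-tetramethyl-3-(triethylsilyloxy)decahydro-1-benzoxepin-7-yl acetate, via B-alkyl-9-BBN 18 (not isolated)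
Conditions: 9-BBN dimer, THF, rt → 50 °C; then 17, PdCl2(dppf) (cat.), AsPh3, Cs2CO3, DMF–H2O, rt
Reagents that add atoms: none
Why: 9-BBN hydroborates the only alkene of 10 at its terminal carbon and the B-alkyl Suzuki–Miyaura coupling joins it to the alkenyl iodide with retention of the Z geometry, aqueous carbonate at room temperature sparing epoxides, ester and silyl groups.

Step 12
Reactants: 19 (3S,5aS,6S,7R,9aS)-6-[(3Z)-6-[(2S,3S)-3-{2-[(2S)-3,3-dimethyloxiran-2-yl]ethyl}-3-methyloxiran-2-yl]-4-[(trimethylsilyl)methyl]hex-3-en-1-yl]-2,2,5a,7-tetramethyl-3-(triethylsilyloxy)decahydro-1-benzoxepin-7-yl acetate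
Product: 22 (3S,5aS,6S,7R,9aS)-6-{2-[(3S,5aS,6R,9aS)-3-hydroxy-2,2,5a-trimethyl-7-methylidenedecahydro-1-benzoxepin-6-yl]ethyl}-2,2,5a,7-tetramethyl-3-(triethylsilyloxy)decahydro-1-benzoxepin-7-yl acetate, via right epoxonium triflate 20 (not isolated), via trimethylsilyl ether 21 (not isolated)
Conditions: Me3SiOTf (1.2 equiv), 2,6-di-tert-butyl-4-methylpyridine, CH2Cl2, −78 °C; then K2CO3, MeOH, 0 °C
Reagents that add atoms: none
Why: Me3SiOTf silylates the terminal epoxide, the oxygen of the neighbouring epoxide opens it at its tertiary carbon to give bicyclic epoxonium 20, the tertiary carbon of 20 is attacked by the CH terminus of the allylsilane with loss of Me3Si+ (which regenerates the silyl triflate), and methanolysis of silyl ether 21 frees the C3 alcohol. The closest known reaction type is the silyl-triflate-promoted tandem oxa-/carbacyclisation of 1,5-diepoxides terminated by enol silanes, alkenes or propargylsilanes, combined with the allylsilane termination of epoxy-polyene cyclisations. The oxepane closes first by a 7-endo opening of the terminal epoxide (O1–C2 bond), and the cyclohexane closes last by a 6-endo-trig attack of the alkene on C5a (C5a–C6 bond) through a chair. C3 and C9a keep the configurations of the (S)-epoxides, C5a is set by inversion at the epoxonium carbon (trans fusion, axial methyl), and C6 is set by the Z geometry of the allylsilane, which puts the linker equatorial in the chair. The step needs oxacyclisation before carbocyclisation, endo opening at both epoxides and a single alkene regioisomer: the fully substituted epoxide carbons direct endo opening, the six-membered contact of the two epoxide units makes the anchimeric opening fast at −78 °C, and the β-silyl effect fixes the attacking carbon and leaves only the exocyclic methylidene.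

Step 13
Reactants: 22 (3S,5aS,6S,7R,9aS)-6-{2-[(3S,5aS,6R,9aS)-3-hydroxy-2,2,5a-trimethyl-7-methylidenedecahydro-1-benzoxepin-6-yl]ethyl}-2,2,5a,7-tetramethyl-3-(triethylsilyloxy)decahydro-1-benzoxepin-7-yl acetate
Product: 23 (3S,5aS,6S,7R,9aS)-6-{2-[(3S,5aS,6S,7S,9aS)-3,7-dihydroxy-2,2,5a,7-tetramethyldecahydro-1-benzoxepin-6-yl]ethyl}-2,2,5a,7-tetramethyl-3-(triethylsilyloxy)decahydro-1-benzoxepin-7-yl acetate
Conditions: Co(acac)2 (cat.), PhSiH3, O2 (1 atm), THF, rt
Reagents that add atoms: dioxygen O=O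
Why: Mukaiyama hydration, in which hydrogen-atom transfer to the methylidene CH2 gives the tertiary C7 radical and O2 should trap it from the equatorial side because the axial face is blocked by the syn-axial C5a methyl, giving the equatorial hydroxyl and axial methyl (7S).

Step 14
Reactants: 23 (3S,5aS,6S,7R,9aS)-6-{2-[(3S,5aS,6S,7S,9aS)-3,7-dihydroxy-2,2,5a,7-tetramethyldecahydro-1-benzoxepin-6-yl]ethyl}-2,2,5a,7-tetramethyl-3-(triethylsilyloxy)decahydro-1-benzoxepin-7-yl acetate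
Product: 24 (3S,5aS,6S,7R,9aS)-6-{2-[(5aS,6S,7S,9aS)-7-hydroxy-2,2,5a,7-tetramethyl-3-oxodecahydro-1-benzoxepin-6-yl]ethyl}-2,2,5a,7-tetramethyl-3-(triethylsilyloxy)decahydro-1-benzoxepin-7-yl acetate
Conditions: Dess–Martin periodinane, NaHCO3, CH2Cl2, rt
Reagents that add atoms: none
Why: Dess–Martin oxidation converts the only secondary alcohol into the C3 ketone, the tertiary alcohol, ester and silyl ether being inert.

Step 15
Reactants: 24 (3S,5aS,6S,7R,9aS)-6-{2-[(5aS,6S,7S,9aS)-7-hydroxy-2,2,5a,7-tetramethyl-3-oxodecahydro-1-benzoxepin-6-yl]ethyl}-2,2,5a,7-tetramethyl-3-(triethylsilyloxy)decahydro-1-benzoxepin-7-yl acetate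
Product: 25 (3S,5aS,6S,7R,9aS)-6-{2-[(5aS,6S,7S,9aS)-7-acetoxy-2,2,5a,7-tetramethyl-3-oxodecahydro-1-benzoxepin-6-yl]ethyl}-2,2,5a,7-tetramethyl-3-(triethylsilyloxy)decahydro-1-benzoxepin-7-yl acetate
Conditions: Ac2O, DMAP, Et3N, CH2Cl2, 40 °C
Reagents that add atoms: acetic anhydride CC(=O)OC(C)=O
Why: DMAP catalysis with excess anhydride acylates the remaining tertiary hydroxyl, the other oxygens being already masked or at the ketone level.

Step 16
Reactants: 25 (3S,5aS,6S,7R,9aS)-6-{2-[(5aS,6S,7S,9aS)-7-acetoxy-2,2,5a,7-tetramethyl-3-oxodecahydro-1-benzoxepin-6-yl]ethyl}-2,2,5a,7-tetramethyl-3-(triethylsilyloxy)decahydro-1-benzoxepin-7-yl acetate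
Product: 26 CNP0298533.1, (3S,5aS,6S,7R,9aS)-6-{2-[(5aS,6S,7S,9aS)-7-acetoxy-2,2,5a,7-tetramethyl-3-oxodecahydro-1-benzoxepin-6-yl]ethyl}-3-hydroxy-2,2,5a,7-tetramethyldecahydro-1-benzoxepin-7-yl acetate
Conditions: HF·pyridine, THF, 0 °C → rt
Reagents that add atoms: none
Why: Fluoride cleaves the Si–O bond of the secondary triethylsilyl ether under conditions that leave both tertiary acetates and the ketone untouched, giving the target.

**Compound list**

1 | (2E,6E)-farnesol | OC/C=C(\C)CC/C=C(\C)CCC=C(C)C | starting material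
2 | (2R,3R)-2,3-epoxyfarnesol, [(2R,3R)-3-methyl-3-[(3E)-4,8-dimethylnona-3,7-dien-1-yl]oxiran-2-yl]methanol | OC[C@H]1O[C@]1(C)CC/C=C(\C)CCC=C(C)C | intermediate
3 | (2S,3R)-2-(iodomethyl)-3-methyl-3-[(3E)-4,8-dimethylnona-3,7-dien-1-yl]oxirane | IC[C@H]1O[C@]1(C)CC/C=C(\C)CCC=C(C)C | intermediate
4 | (3R,6E)-nerolidol | C=C[C@](C)(O)CC/C=C(\C)CCC=C(C)C | intermediate
5 | (3R,6E)-nerolidyl acetate | C=C[C@](C)(OC(C)=O)CC/C=C(\C)CCC=C(C)C | intermediate
6 | (3R)-5-[(2S,3S)-3-{2-[(2S)-3,3-dimethyloxiran-2-yl]ethyl}-3-methyloxiran-2-yl]-3-methylpent-1-en-3-yl acetate | C=C[C@](C)(OC(C)=O)CC[C@@H]1O[C@@]1(C)CC[C@@H]1OC1(C)C | intermediate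
7 | allyltrimethylsilane | C=CC[Si](C)(C)C | starting material
8 | (2E,4R)-6-[(2S,3S)-3-{2-[(2S)-3,3-dimethyloxiran-2-yl]ethyl}-3-methyloxiran-2-yl]-4-methyl-1-(trimethylsilyl)hex-2-en-4-yl acetate | C[Si](C)(C)C/C=C/[C@](C)(OC(C)=O)CC[C@@H]1O[C@@]1(C)CC[C@@H]1OC1(C)C | intermediate
9 | left epoxonium triflate: 1-oxoniabicyclo[4.1.0]heptane with 2,2,6-trimethyl, 3-(triethylsilyloxy) and, on C7, the (3R,4E)-3-acetoxy-3-methyl-6-(trimethylsilyl)hex-4-en-1-yl chain | C[Si](C)(C)C/C=C/[C@](C)(OC(C)=O)CC[C@@H]1[O+]2[C@@]1(C)CC[C@H](O[Si](CC)(CC)CC)C2(C)C.[O-]S(=O)(=O)C(F)(F)F | intermediate (not isolated)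
10 | (3S,5aS,6S,7R,9aS)-6-ethenyl-2,2,5a,7-tetramethyl-3-(triethylsilyloxy)decahydro-1-benzoxepin-7-yl acetate | CC(=O)O[C@]1(C)CC[C@@H]2OC(C)(C)[C@@H](O[Si](CC)(CC)CC)CC[C@@]2(C)[C@@H]1C=C | intermediate
11 | geranyl bromide, (2E)-1-bromo-3,7-dimethylocta-2,6-diene | BrC/C=C(\C)CCC=C(C)C | starting material
12 | propargyl bromide | C#CCBr | starting material
13 | 1,3-dilithiopropyne | [Li]CC#C[Li] | intermediate (not isolated)
14 | (5E)-6,10-dimethylundeca-5,9-dien-1-yne | C#CCC/C=C(\C)CCC=C(C)C | intermediate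
15 | [(1Z,5E)-6,10-dimethyl-2-[(trimethylsilyl)methyl]undeca-1,5,9-trien-1-yl]copper | [Cu]/C=C(\C[Si](C)(C)C)CC/C=C(\C)CCC=C(C)C | intermediate (not isolated)
16 | trimethyl[(2Z,5E)-2-(iodomethylidene)-6,10-dimethylundeca-5,9-dien-1-yl]silane | I/C=C(\C[Si](C)(C)C)CC/C=C(\C)CCC=C(C)C | intermediate
17 | trimethyl[(2Z)-2-(iodomethylidene)-4-[(2S,3S)-3-{2-[(2S)-3,3-dimethyloxiran-2-yl]ethyl}-3-methyloxiran-2-yl]butyl]silane | I/C=C(\C[Si](C)(C)C)CC[C@@H]1O[C@@]1(C)CC[C@@H]1OC1(C)C | intermediate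
18 | 9-{2-[(3S,5aS,6S,7R,9aS)-7-acetoxy-2,2,5a,7-tetramethyl-3-(triethylsilyloxy)decahydro-1-benzoxepin-6-yl]ethyl}-9-borabicyclo[3.3.1]nonane | CC(=O)O[C@]1(C)CC[C@@H]2OC(C)(C)[C@@H](O[Si](CC)(CC)CC)CC[C@@]2(C)[C@@H]1CCB1C2CCCC1CCC2 | intermediate (not isolated)
19 | (3S,5aS,6S,7R,9aS)-6-[(3Z)-6-[(2S,3S)-3-{2-[(2S)-3,3-dimethyloxiran-2-yl]ethyl}-3-methyloxiran-2-yl]-4-[(trimethylsilyl)methyl]hex-3-en-1-yl]-2,2,5a,7-tetramethyl-3-(triethylsilyloxy)decahydro-1-benzoxepin-7-yl acetate | CC(=O)O[C@]1(C)CC[C@@H]2OC(C)(C)[C@@H](O[Si](CC)(CC)CC)CC[C@@]2(C)[C@@H]1CC/C=C(\C[Si](C)(C)C)CC[C@@H]1O[C@@]1(C)CC[C@@H]1OC1(C)C | intermediate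
20 | right epoxonium triflate: 19 in which the inner epoxide oxygen is bonded to the former terminal epoxide carbon C2 (1-oxoniabicyclo[4.1.0]heptane, 2,2,6-trimethyl, 3-trimethylsilyloxy) | CC(=O)O[C@]1(C)CC[C@@H]2OC(C)(C)[C@@H](O[Si](CC)(CC)CC)CC[C@@]2(C)[C@@H]1CC/C=C(\C[Si](C)(C)C)CC[C@@H]1[O+]2[C@@]1(C)CC[C@H](O[Si](C)(C)C)C2(C)C.[O-]S(=O)(=O)C(F)(F)F | intermediate (not isolated)
21 | (3S,5aS,6S,7R,9aS)-6-{2-[(3S,5aS,6R,9aS)-2,2,5a-trimethyl-7-methylidene-3-(trimethylsilyloxy)decahydro-1-benzoxepin-6-yl]ethyl}-2,2,5a,7-tetramethyl-3-(triethylsilyloxy)decahydro-1-benzoxepin-7-yl acetate | CC(=O)O[C@]1(C)CC[C@@H]2OC(C)(C)[C@@H](O[Si](CC)(CC)CC)CC[C@@]2(C)[C@@H]1CC[C@H]1[C@]2(C)CC[C@H](O[Si](C)(C)C)C(C)(C)O[C@H]2CCC1=C | intermediate (not isolated)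
22 | (3S,5aS,6S,7R,9aS)-6-{2-[(3S,5aS,6R,9aS)-3-hydroxy-2,2,5a-trimethyl-7-methylidenedecahydro-1-benzoxepin-6-yl]ethyl}-2,2,5a,7-tetramethyl-3-(triethylsilyloxy)decahydro-1-benzoxepin-7-yl acetate | CC(=O)O[C@]1(C)CC[C@@H]2OC(C)(C)[C@@H](O[Si](CC)(CC)CC)CC[C@@]2(C)[C@@H]1CC[C@H]1[C@]2(C)CC[C@H](O)C(C)(C)O[C@H]2CCC1=C | intermediate
23 | (3S,5aS,6S,7R,9aS)-6-{2-[(3S,5aS,6S,7S,9aS)-3,7-dihydroxy-2,2,5a,7-tetramethyldecahydro-1-benzoxepin-6-yl]ethyl}-2,2,5a,7-tetramethyl-3-(triethylsilyloxy)decahydro-1-benzoxepin-7-yl acetate | CC(=O)O[C@]1(C)CC[C@@H]2OC(C)(C)[C@@H](O[Si](CC)(CC)CC)CC[C@@]2(C)[C@@H]1CC[C@H]1[C@]2(C)CC[C@H](O)C(C)(C)O[C@H]2CC[C@]1(C)O | intermediate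
24 | (3S,5aS,6S,7R,9aS)-6-{2-[(5aS,6S,7S,9aS)-7-hydroxy-2,2,5a,7-tetramethyl-3-oxodecahydro-1-benzoxepin-6-yl]ethyl}-2,2,5a,7-tetramethyl-3-(triethylsilyloxy)decahydro-1-benzoxepin-7-yl acetate | CC(=O)O[C@]1(C)CC[C@@H]2OC(C)(C)[C@@H](O[Si](CC)(CC)CC)CC[C@@]2(C)[C@@H]1CC[C@H]1[C@]2(C)CCC(=O)C(C)(C)O[C@H]2CC[C@]1(C)O | intermediate
25 | (3S,5aS,6S,7R,9aS)-6-{2-[(5aS,6S,7S,9aS)-7-acetoxy-2,2,5a,7-tetramethyl-3-oxodecahydro-1-benzoxepin-6-yl]ethyl}-2,2,5a,7-tetramethyl-3-(triethylsilyloxy)decahydro-1-benzoxepin-7-yl acetate | CC(=O)O[C@]1(C)CC[C@@H]2OC(C)(C)[C@@H](O[Si](CC)(CC)CC)CC[C@@]2(C)[C@@H]1CC[C@H]1[C@]2(C)CCC(=O)C(C)(C)O[C@H]2CC[C@]1(C)OC(C)=O | intermediate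
26 | CNP0298533.1, (3S,5aS,6S,7R,9aS)-6-{2-[(5aS,6S,7S,9aS)-7-acetoxy-2,2,5a,7-tetramethyl-3-oxodecahydro-1-benzoxepin-6-yl]ethyl}-3-hydroxy-2,2,5a,7-tetramethyldecahydro-1-benzoxepin-7-yl acetate | CC(=O)O[C@]1(C)CC[C@@H]2OC(C)(C)[C@@H](O)CC[C@@]2(C)[C@@H]1CC[C@H]1[C@]2(C)CCC(=O)C(C)(C)O[C@H]2CC[C@]1(C)OC(C)=O | target

**Step count and risks**

Total step count: 16. Longest linear sequence: 13 steps (steps 1–7, then 11–16); the right-hand fragment takes steps 8–10.

Most likely to fail, step 12: the strongly nucleophilic allylsilane may attack the silylated inner epoxide before the epoxide–epoxide oxacyclisation (carbocyclisation first, outer epoxide left uncyclised), or it may be protodesilylated. The fallback sets out from 14 (and uses 18) and comes back to the route at 23; it exchanges the terminator for a plain trisubstituted alkene, the weaker nucleophile for which the oxepane-first order is best established. Zirconium-catalysed carboalumination of 14 (AlMe3, Cp2ZrCl2, then I2) should give (1E,5E)-1-iodo-2,6,10-trimethylundeca-1,5,9-triene F1. Shi epoxidation as in step 10 should give its bis-epoxide F2, and coupling with 18 as in step 11 the methyl-terminated bis-epoxide F3. The same silyl triflate cascade then ends by proton loss and should give 21 together with its endocyclic alkene isomer, silyl ether F4 (any tetrasubstituted isomer is lost). Methanolysis gives 22 and the endocyclic alcohol F5, and both alkenes pass through the same tertiary C7 radical in the hydration of step 13 and so converge on 23.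

Step 7: Lewis-acid ionisation of the tertiary allylic acetate, assisted by the δ-silyl group (1,4-elimination to a diene), may compete with epoxide activation. The fallback sets out from 4 and comes back at 10; it cyclises first and acetylates afterwards. Silylation of 4 (Me3SiCl, imidazole) gives (3R,6E)-nerolidyl trimethylsilyl ether F6, a far poorer leaving group. Shi epoxidation as in step 5 gives silyl ether bis-epoxide F7, and cross-metathesis with 7 gives silyl ether allylsilane F8. The Et3SiOTf cascade gives bicyclic bis-silyl ether F9, and K2CO3/MeOH removes only the tertiary trimethylsilyl group to give tertiary alcohol F10. Forcing acetylation (Ac2O, DMAP, 60 °C) then returns to 10.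

Step 10: chemoselectivity may be lost through oxidation of the iodo-allylsilane alkene, or of iodine, by the dioxirane. The fallback sets out from 14 (and uses 18) and comes back at 19; it epoxidises before the allylsilane exists and reverses the polarity of the coupling. Shi epoxidation of 14, whose alkyne is inert, gives diepoxy alkyne F11. Copper-catalysed borylative alkylation (B2pin2, CuCl, Xantphos, NaOtBu, ICH2SiMe3; syn addition with boron on the terminal carbon) gives (Z)-alkenylboronate F12. Borane 18 is converted with I2/NaOMe into primary iodide F13, and alkyl–alkenyl Suzuki–Miyaura coupling of F13 with F12 (Pd(OAc)2, P(t-Bu)2Me, K3PO4·H2O) gives 19.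

Further compounds
F1 | step 12 | (1E,5E)-1-iodo-2,6,10-trimethylundeca-1,5,9-triene | I/C=C(\C)CC/C=C(\C)CCC=C(C)C
F2 | step 12 | (2S,3S)-2-[(3E)-4-iodo-3-methylbut-3-en-1-yl]-3-{2-[(2S)-3,3-dimethyloxiran-2-yl]ethyl}-3-methyloxirane | I/C=C(\C)CC[C@@H]1O[C@@]1(C)CC[C@@H]1OC1(C)C
F3 | step 12 | methyl-terminated bis-epoxide, (3S,5aS,6S,7R,9aS)-6-[(3E)-6-[(2S,3S)-3-{2-[(2S)-3,3-dimethyloxiran-2-yl]ethyl}-3-methyloxiran-2-yl]-4-methylhex-3-en-1-yl]-2,2,5a,7-tetramethyl-3-(triethylsilyloxy)decahydro-1-benzoxepin-7-yl acetate | CC(=O)O[C@]1(C)CC[C@@H]2OC(C)(C)[C@@H](O[Si](CC)(CC)CC)CC[C@@]2(C)[C@@H]1CC/C=C(\C)CC[C@@H]1O[C@@]1(C)CC[C@@H]1OC1(C)C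
F4 | step 12 | endocyclic (C7=C8) alkene isomer of 21, right half 2,2,5a,7-tetramethyl-3-(trimethylsilyloxy)-2,3,4,5,5a,6,9,9a-octahydro-1-benzoxepin-6-yl | CC(=O)O[C@]1(C)CC[C@@H]2OC(C)(C)[C@@H](O[Si](CC)(CC)CC)CC[C@@]2(C)[C@@H]1CC[C@H]1[C@]2(C)CC[C@H](O[Si](C)(C)C)C(C)(C)O[C@H]2CC=C1C
F5 | step 12 | endocyclic (C7=C8) alkene isomer of 22, right half 3-hydroxy-2,2,5a,7-tetramethyl-2,3,4,5,5a,6,9,9a-octahydro-1-benzoxepin-6-yl | CC(=O)O[C@]1(C)CC[C@@H]2OC(C)(C)[C@@H](O[Si](CC)(CC)CC)CC[C@@]2(C)[C@@H]1CC[C@H]1[C@]2(C)CC[C@H](O)C(C)(C)O[C@H]2CC=C1C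
F6 | step 7 | (3R,6E)-nerolidyl trimethylsilyl ether | C=C[C@](C)(O[Si](C)(C)C)CC/C=C(\C)CCC=C(C)C
F7 | step 7 | silyl ether bis-epoxide, trimethyl{[(3R)-5-[(2S,3S)-3-{2-[(2S)-3,3-dimethyloxiran-2-yl]ethyl}-3-methyloxiran-2-yl]-3-methylpent-1-en-3-yl]oxy}silane | C=C[C@](C)(O[Si](C)(C)C)CC[C@@H]1O[C@@]1(C)CC[C@@H]1OC1(C)C
F8 | step 7 | silyl ether allylsilane, (2E,4R)-4-methyl-1-(trimethylsilyl)-4-(trimethylsilyloxy)hex-2-ene carrying the bis-epoxide unit of 8 on C6 | C[Si](C)(C)C/C=C/[C@](C)(O[Si](C)(C)C)CC[C@@H]1O[C@@]1(C)CC[C@@H]1OC1(C)C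
F9 | step 7 | bicyclic bis-silyl ether, (3S,5aS,6S,7R,9aS)-6-ethenyl-2,2,5a,7-tetramethyl-3-(triethylsilyloxy)-7-(trimethylsilyloxy)decahydro-1-benzoxepine | C[Si](C)(C)O[C@]1(C)CC[C@@H]2OC(C)(C)[C@@H](O[Si](CC)(CC)CC)CC[C@@]2(C)[C@@H]1C=C
F10 | step 7 | tertiary alcohol, (3S,5aS,6S,7R,9aS)-6-ethenyl-2,2,5a,7-tetramethyl-3-(triethylsilyloxy)decahydro-1-benzoxepin-7-ol | O[C@]1(C)CC[C@@H]2OC(C)(C)[C@@H](O[Si](CC)(CC)CC)CC[C@@]2(C)[C@@H]1C=C
F11 | step 10 | diepoxy alkyne, (2S,3S)-2-(but-3-yn-1-yl)-3-{2-[(2S)-3,3-dimethyloxiran-2-yl]ethyl}-3-methyloxirane | C#CCC[C@@H]1O[C@@]1(C)CC[C@@H]1OC1(C)C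
F12 | step 10 | (Z)-alkenylboronate, pinacol ester of the boronic acid corresponding to iodide 17 (boron in place of iodine) | CC1(C)OB(/C=C(\C[Si](C)(C)C)CC[C@@H]2O[C@@]2(C)CC[C@@H]2OC2(C)C)OC1(C)C
F13 | step 10 | primary iodide, (3S,5aS,6S,7R,9aS)-6-(2-iodoethyl)-2,2,5a,7-tetramethyl-3-(triethylsilyloxy)decahydro-1-benzoxepin-7-yl acetate | CC(=O)O[C@]1(C)CC[C@@H]2OC(C)(C)[C@@H](O[Si](CC)(CC)CC)CC[C@@]2(C)[C@@H]1CCI
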